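**Assumption:** the SMILES is read as (−)-epigallocatechin 3-O-gallate-(4β→6)-(+)-gallocatechin (upper unit 2R,3R,4S; lower unit 2R,3S), and commercial (+)-dihydromyricetin is taken to be the (2R,3R) isomer.

## Retrosynthetic overview

1. Last step: global hydrogenolysis of a per-benzylated dimer (13 O-benzyl groups, 2 aryl bromides).
2. Interflavan C4–C6′ bond: Lewis-acid SN1 Friedel–Crafts coupling of a 4-alkoxy upper unit with the lower unit; C8 is brominated in both partners so that C6′ reacts.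
3. Lower unit (C-ring already present): from (+)-dihydromyricetin by benzylation, C4 deoxygenation and C8 bromination.
4. Upper C-ring de novo: C3 is nitromethane, used as a masked carbonyl (acyl-anion equivalent) joined to two aldehyde carbons. A Henry condensation with the B-ring aldehyde makes C2–C3; the key enantioselective oxa-Michael/nitro-aldol cascade with the A-ring salicylaldehyde makes O1–C2 and C3–C4 and closes the pyran ring.
5. Then Nef reaction to the 3-ketone, L-Selectride to the 2,3-cis alcohol, C8 bromination, C4 oxidation and galloylation.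

## Route

**Step 1**
Reactants: 1 2,4,6-trihydroxybenzaldehyde
Product: 2 2,4-bis(benzyloxy)-6-hydroxybenzaldehyde
Conditions: BnBr (2.05 equiv), K2CO3 (2.1 equiv), DMF, 0 °C → rt
Reagents that add atoms: benzyl bromide (BrCc1ccccc1)
Why: Williamson etherification; the 4-OH and one ortho-OH are alkylated, while the last ortho-OH is held in a strong hydrogen bond to the formyl group and stays free with 2 equiv of halide.

**Step 2**
Reactants: 3 3,4,5-tris(benzyloxy)benzaldehyde; 4 nitromethane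
Product: 5 (E)-1,2,3-tris(benzyloxy)-5-(2-nitrovinyl)benzene
Conditions: MeNO2 (excess), NH4OAc (cat.), AcOH, 100 °C
Reagents that add atoms: none
Why: Henry (nitro-aldol) condensation with dehydration gives the conjugated E-nitroalkene; nitromethane supplies C3 of the upper flavan as a masked carbonyl carbon.

**Step 3 (key step)**
Reactants: 2 2,4-bis(benzyloxy)-6-hydroxybenzaldehyde; 5 (E)-1,2,3-tris(benzyloxy)-5-(2-nitrovinyl)benzene
Product: 7 (2R)-5,7-bis(benzyloxy)-3-nitro-2-[3,4,5-tris(benzyloxy)phenyl]-2H-chromene, via 3-nitrochroman-4-ol 6 (not isolated)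
Conditions: 5 (1.2 equiv), epi-quinine-derived 3,5-(CF3)2C6H3-thiourea (10 mol %; pseudo-enantiomer chosen to give 2R), toluene, 4 Å MS, 0 °C → rt; recrystallise to raise ee
Reagents that add atoms: none
Why: Organocatalytic tandem oxa-Michael–Henry–dehydration: the catalyst-bound phenoxide adds to one face of the thiourea-activated nitroalkene and so sets C2 (R); the resulting nitronate, an acyl-anion equivalent for C3, attacks the neighbouring formyl carbon (C4) to close the pyran ring, and loss of water drives the sequence.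

**Step 4**
Reactants: 7 (2R)-5,7-bis(benzyloxy)-3-nitro-2-[3,4,5-tris(benzyloxy)phenyl]-2H-chromene
Product: 8 (2R)-5,7-bis(benzyloxy)-2-[3,4,5-tris(benzyloxy)phenyl]chroman-3-one
Conditions: Fe powder (6 equiv), AcOH/THF/H2O, 45 °C
Reagents that add atoms: water (O)
Why: Reductive Nef reaction (dissolving-metal reduction of the conjugated nitroalkene to the imine oxidation level and hydrolysis in situ, as for aryl-nitropropenes) unmasks the C3 carbonyl; C2 is not involved and the mild acid is kept at ≤45 °C to limit enolisation towards C2.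

**Step 5**
Reactants: 8 (2R)-5,7-bis(benzyloxy)-2-[3,4,5-tris(benzyloxy)phenyl]chroman-3-one
Product: 9 (2R,3R)-5,7-bis(benzyloxy)-2-[3,4,5-tris(benzyloxy)phenyl]chroman-3-ol (penta-O-benzyl-epigallocatechin)
Conditions: L-Selectride (1.5 equiv), LiBr, THF, −78 °C; then H2O
Reagents that add atoms: none
Why: The bulky hydride adds to the C3 ketone from the face opposite the C2 aryl group, giving the axial 3-OH and thus the 2,3-cis (2R,3R) alcohol; this is the standard ketone reduction used to convert catechin-type into epicatechin-type units.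

**Step 6**
Reactants: 9 penta-O-benzyl-epigallocatechin
Product: 10 (2R,3R)-5,7-bis(benzyloxy)-8-bromo-2-[3,4,5-tris(benzyloxy)phenyl]chroman-3-ol
Conditions: NBS (1.0 equiv), CH2Cl2, −78 °C → rt
Reagents that add atoms: N-bromosuccinimide (O=C1CCC(=O)N1Br)
Why: Electrophilic aromatic bromination at C8, the most nucleophilic position of the 5,7-dialkoxy A-ring, blocks the site through which the later electrophile would self-condense.

**Step 7**
Reactants: 10 8-bromo-penta-O-benzyl-epigallocatechin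
Product: 11 8-bromo-4β-(2-ethoxyethoxy)-penta-O-benzyl-epigallocatechin (2R; 2,3-cis; 3,4-trans; 4S)
Conditions: DDQ (2 equiv), 2-ethoxyethanol (5 equiv), CH2Cl2, rt
Reagents that add atoms: 2-ethoxyethanol (CCOCCO)
Why: DDQ benzylic oxidation; hydride abstraction from C4 gives the A-ring-stabilised cation, which the alcohol traps anti to the C3 oxygen (4β; this centre is re-ionised in step 12).

**Step 8**
Reactants: 11 8-bromo-4β-(2-ethoxyethoxy)-penta-O-benzyl-epigallocatechin; 12 3,4,5-tris(benzyloxy)benzoic acid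
Product: 13 8-bromo-4β-(2-ethoxyethoxy)-penta-O-benzyl-epigallocatechin 3-O-[3,4,5-tris(benzyloxy)benzoate]
Conditions: DCC, DMAP, CH2Cl2, rt
Reagents that add atoms: none
Why: Steglich esterification of the axial 3-OH; no stereocentre is touched and the acid-labile C4 ether survives the neutral conditions.

**Step 9**
Reactants: 14 (+)-dihydromyricetin (2R,3R)
Product: 15 (2R,3R)-5,7-bis(benzyloxy)-3-hydroxy-2-[3,4,5-tris(benzyloxy)phenyl]chroman-4-one
Conditions: BnBr (5.5 equiv), K2CO3, DMF, N2, 0 °C → rt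
Reagents that add atoms: benzyl bromide (BrCc1ccccc1)
Why: Williamson etherification of the five phenols under carbonate (the aliphatic 3-OH is not deprotonated); N2 and rt avoid base-induced oxidation or ring opening of the dihydroflavonol.

**Step 10**
Reactants: 15 penta-O-benzyl-dihydromyricetin
Product: 17 (2R,3S)-5,7-bis(benzyloxy)-2-[3,4,5-tris(benzyloxy)phenyl]chroman-3-ol (penta-O-benzyl-gallocatechin), via flavan-3,4-diol 16 (not isolated)
Conditions: NaBH4, THF/EtOH, 0 °C; aqueous quench, crude diol taken on; Et3SiH (3 equiv), TFA, CH2Cl2, −20 → 0 °C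
Reagents that add atoms: none
Why: Ketone reduction, then ionic hydrogenation of the benzylic C4–OH via the A-ring-stabilised cation, removes the C4 oxygen; C2 and C3 are untouched, so the (2R,3R) dihydroflavonol becomes the (2R,3S) 2,3-trans flavan-3-ol.

**Step 11**
Reactants: 17 penta-O-benzyl-gallocatechin
Product: 18 (2R,3S)-5,7-bis(benzyloxy)-8-bromo-2-[3,4,5-tris(benzyloxy)phenyl]chroman-3-ol
Conditions: NBS (1.0 equiv), CH2Cl2, −78 °C → rt
Reagents that add atoms: N-bromosuccinimide (O=C1CCC(=O)N1Br)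
Why: Electrophilic aromatic bromination at C8 leaves C6 as the only free nucleophilic position of the lower unit.

**Step 12**
Reactants: 13 upper-unit electrophile; 18 8-bromo-penta-O-benzyl-gallocatechin
Product: 19 8-bromo-penta-O-benzyl-epigallocatechin 3-O-(tri-O-benzylgallate)-(4β→6)-8-bromo-penta-O-benzyl-gallocatechin
Conditions: 18 (3 equiv, excess recovered), TMSOTf (0.2 equiv), CH2Cl2, −40 → −20 °C, slow addition of 13; Et3N quench
Reagents that add atoms: none
Why: Lewis-acid SN1-type Friedel–Crafts alkylation; ionisation of the C4 ether gives the flavan-4-yl cation, the C3 gallate on the α face shields it so the arene adds from the β face (3,4-trans, 4R), and with C8 brominated in both partners C6 of 18 (in excess) is the reacting site.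

**Step 13**
Reactants: 19 protected dimer
Product: 20 (−)-epigallocatechin 3-O-gallate-(4β→6)-(+)-gallocatechin (target)
Conditions: H2 (1 atm), 20% Pd(OH)2/C, NaOAc (2.5 equiv), THF/MeOH/H2O, rt; filter under N2, Sephadex LH-20
Reagents that add atoms: none
Why: Pd-catalysed hydrogenolysis cleaves all thirteen benzyl ethers and both aryl C–Br bonds without touching the gallate ester, the interflavan bond or any stereocentre; acetate buffers the HBr formed.

## Compound list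

1 | 2,4,6-trihydroxybenzaldehyde | O=Cc1c(O)cc(O)cc1O | starting material
2 | 2,4-bis(benzyloxy)-6-hydroxybenzaldehyde | O=Cc1c(O)cc(OCc2ccccc2)cc1OCc1ccccc1 | intermediate
3 | 3,4,5-tris(benzyloxy)benzaldehyde | O=Cc1cc(OCc2ccccc2)c(OCc2ccccc2)c(OCc2ccccc2)c1 | starting material
4 | nitromethane | C[N+](=O)[O-] | starting material
5 | (E)-1,2,3-tris(benzyloxy)-5-(2-nitrovinyl)benzene | [O-][N+](=O)/C=C/c1cc(OCc2ccccc2)c(OCc2ccccc2)c(OCc2ccccc2)c1 | intermediate
6 | (2R)-5,7-bis(benzyloxy)-3-nitro-2-[3,4,5-tris(benzyloxy)phenyl]chroman-4-ol (C3/C4 mixture, not isolated) | [O-][N+](=O)C1C(O)c2c(OCc3ccccc3)cc(OCc3ccccc3)cc2O[C@@H]1c1cc(OCc2ccccc2)c(OCc2ccccc2)c(OCc2ccccc2)c1 | intermediate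
7 | (2R)-5,7-bis(benzyloxy)-3-nitro-2-[3,4,5-tris(benzyloxy)phenyl]-2H-chromene | [O-][N+](=O)C1=Cc2c(OCc3ccccc3)cc(OCc3ccccc3)cc2O[C@@H]1c1cc(OCc2ccccc2)c(OCc2ccccc2)c(OCc2ccccc2)c1 | intermediate
8 | (2R)-5,7-bis(benzyloxy)-2-[3,4,5-tris(benzyloxy)phenyl]chroman-3-one | O=C1Cc2c(OCc3ccccc3)cc(OCc3ccccc3)cc2O[C@@H]1c1cc(OCc2ccccc2)c(OCc2ccccc2)c(OCc2ccccc2)c1 | intermediate
9 | (2R,3R)-5,7-bis(benzyloxy)-2-[3,4,5-tris(benzyloxy)phenyl]chroman-3-ol (penta-O-benzyl-epigallocatechin) | O[C@@H]1Cc2c(OCc3ccccc3)cc(OCc3ccccc3)cc2O[C@@H]1c1cc(OCc2ccccc2)c(OCc2ccccc2)c(OCc2ccccc2)c1 | intermediate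
10 | (2R,3R)-5,7-bis(benzyloxy)-8-bromo-2-[3,4,5-tris(benzyloxy)phenyl]chroman-3-ol | O[C@@H]1Cc2c(OCc3ccccc3)cc(OCc3ccccc3)c(Br)c2O[C@@H]1c1cc(OCc2ccccc2)c(OCc2ccccc2)c(OCc2ccccc2)c1 | intermediate
11 | 8-bromo-4β-(2-ethoxyethoxy)-penta-O-benzyl-epigallocatechin (2R; 2,3-cis; 3,4-trans; 4S) | O[C@@H]1[C@@H](OCCOCC)c2c(OCc3ccccc3)cc(OCc3ccccc3)c(Br)c2O[C@@H]1c1cc(OCc2ccccc2)c(OCc2ccccc2)c(OCc2ccccc2)c1 | intermediate
12 | 3,4,5-tris(benzyloxy)benzoic acid | O=C(O)c1cc(OCc2ccccc2)c(OCc2ccccc2)c(OCc2ccccc2)c1 | starting material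
13 | 8-bromo-4β-(2-ethoxyethoxy)-penta-O-benzyl-epigallocatechin 3-O-[3,4,5-tris(benzyloxy)benzoate] | O=C(O[C@@H]1[C@@H](OCCOCC)c2c(OCc3ccccc3)cc(OCc3ccccc3)c(Br)c2O[C@@H]1c1cc(OCc2ccccc2)c(OCc2ccccc2)c(OCc2ccccc2)c1)c1cc(OCc2ccccc2)c(OCc2ccccc2)c(OCc2ccccc2)c1 | intermediate
14 | (+)-dihydromyricetin, (2R,3R) | O[C@H]1C(=O)c2c(O)cc(O)cc2O[C@@H]1c1cc(O)c(O)c(O)c1 | starting material
15 | (2R,3R)-5,7-bis(benzyloxy)-3-hydroxy-2-[3,4,5-tris(benzyloxy)phenyl]chroman-4-one | O[C@H]1C(=O)c2c(OCc3ccccc3)cc(OCc3ccccc3)cc2O[C@@H]1c1cc(OCc2ccccc2)c(OCc2ccccc2)c(OCc2ccccc2)c1 | intermediate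
16 | (2R,3S,4R)-5,7-bis(benzyloxy)-2-[3,4,5-tris(benzyloxy)phenyl]chroman-3,4-diol (main 3,4-trans isomer, not isolated) | O[C@H]1[C@H](O)c2c(OCc3ccccc3)cc(OCc3ccccc3)cc2O[C@@H]1c1cc(OCc2ccccc2)c(OCc2ccccc2)c(OCc2ccccc2)c1 | intermediate
17 | (2R,3S)-5,7-bis(benzyloxy)-2-[3,4,5-tris(benzyloxy)phenyl]chroman-3-ol (penta-O-benzyl-gallocatechin) | O[C@H]1Cc2c(OCc3ccccc3)cc(OCc3ccccc3)cc2O[C@@H]1c1cc(OCc2ccccc2)c(OCc2ccccc2)c(OCc2ccccc2)c1 | intermediate
18 | (2R,3S)-5,7-bis(benzyloxy)-8-bromo-2-[3,4,5-tris(benzyloxy)phenyl]chroman-3-ol | O[C@H]1Cc2c(OCc3ccccc3)cc(OCc3ccccc3)c(Br)c2O[C@@H]1c1cc(OCc2ccccc2)c(OCc2ccccc2)c(OCc2ccccc2)c1 | intermediate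
19 | 8-bromo-penta-O-benzyl-epigallocatechin 3-O-(tri-O-benzylgallate)-(4β→6)-8-bromo-penta-O-benzyl-gallocatechin | O=C(O[C@@H]1[C@@H](c2c(OCc3ccccc3)c(Br)c3c(c2OCc2ccccc2)C[C@H](O)[C@@H](c2cc(OCc4ccccc4)c(OCc4ccccc4)c(OCc4ccccc4)c2)O3)c2c(OCc3ccccc3)cc(OCc3ccccc3)c(Br)c2O[C@@H]1c1cc(OCc2ccccc2)c(OCc2ccccc2)c(OCc2ccccc2)c1)c1cc(OCc2ccccc2)c(OCc2ccccc2)c(OCc2ccccc2)c1 | intermediate
20 | (−)-epigallocatechin 3-O-gallate-(4β→6)-(+)-gallocatechin (upper 2R,3R,4S; lower 2R,3S) | O=C(O[C@@H]1[C@@H](c2c(O)cc3c(c2O)C[C@H](O)[C@@H](c2cc(O)c(O)c(O)c2)O3)c2c(O)cc(O)cc2O[C@@H]1c1cc(O)c(O)c(O)c1)c1cc(O)c(O)c(O)c1 | target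

## Step count and risks

Total: 13 steps. Longest linear sequence: 9 steps (1 → 3 → 4 → 5 → 6 → 7 → 8 → 12 → 13); the lower unit takes 3 steps (9–11).

The three steps most likely to fail:

**Step 3.** The formyl group of 2 sits between two ortho oxygens on an electron-rich ring, so rate and enantioselectivity of the cascade may fall short. Fallback: set out again from 2 and 5 and run the same cascade with DABCO instead of the chiral catalyst to give the racemic nitrochromene F1. Fe/AcOH converts it into the racemic flavan-3-one F2. Both C2 and C3 are then set by Ru–TsDPEN transfer hydrogenation (HCO2H/Et3N) under dynamic kinetic resolution: C2 epimerises through the enol and hydride is delivered anti to the 2-aryl group, by analogy with α-aryl cyclic ketones. This returns to the route at 9.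

**Step 4.** Metal/acid reduction may partly epimerise C2 or cleave the C2–O bond. Fallback: from 7, conjugate hydride reduction (NaBH4, THF/MeOH, −20 °C) gives the trans-3-nitroflavan F3, and a buffered TiCl3 Nef reaction (NH4OAc, pH about 5) then returns to 8.

**Step 12.** C6 of 18 is flanked by two benzyloxy groups, the C4 cation carries the bulky gallate, and C6 of 13 can compete. Fallback: from 18, benzylate the 3-OH (NaH, BnBr, DMF) to give the hexa-O-benzyl ether F4. Couple it with the gallate-free, less hindered electrophile 11 (TMSOTf, CH2Cl2, −40 °C) to give the 4β→6 dimer F5, whose only free hydroxyl is the upper 3-OH. Esterify that with 12 (DCC, DMAP) to give the fully protected dimer F6, and hydrogenolyse as in step 13 to return to 20.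

## Further compounds

F1 | step 3 | racemic 5,7-bis(benzyloxy)-3-nitro-2-[3,4,5-tris(benzyloxy)phenyl]-2H-chromene | [O-][N+](=O)C1=Cc2c(OCc3ccccc3)cc(OCc3ccccc3)cc2OC1c1cc(OCc2ccccc2)c(OCc2ccccc2)c(OCc2ccccc2)c1
F2 | step 3 | racemic 5,7-bis(benzyloxy)-2-[3,4,5-tris(benzyloxy)phenyl]chroman-3-one | O=C1Cc2c(OCc3ccccc3)cc(OCc3ccccc3)cc2OC1c1cc(OCc2ccccc2)c(OCc2ccccc2)c(OCc2ccccc2)c1
F3 | step 4 | (2R,3S)-5,7-bis(benzyloxy)-3-nitro-2-[3,4,5-tris(benzyloxy)phenyl]chromane (2,3-trans) | [O-][N+](=O)[C@H]1Cc2c(OCc3ccccc3)cc(OCc3ccccc3)cc2O[C@@H]1c1cc(OCc2ccccc2)c(OCc2ccccc2)c(OCc2ccccc2)c1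
F4 | step 12 | (2R,3S)-3,5,7-tris(benzyloxy)-8-bromo-2-[3,4,5-tris(benzyloxy)phenyl]chromane | c1ccccc1CO[C@H]1Cc2c(OCc3ccccc3)cc(OCc3ccccc3)c(Br)c2O[C@@H]1c1cc(OCc2ccccc2)c(OCc2ccccc2)c(OCc2ccccc2)c1
F5 | step 12 | 8-bromo-penta-O-benzyl-epigallocatechin-(4β→6)-8-bromo-hexa-O-benzyl-gallocatechin (upper 3-OH free) | O[C@@H]1[C@@H](c2c(OCc3ccccc3)c(Br)c3c(c2OCc2ccccc2)C[C@H](OCc2ccccc2)[C@@H](c2cc(OCc4ccccc4)c(OCc4ccccc4)c(OCc4ccccc4)c2)O3)c2c(OCc3ccccc3)cc(OCc3ccccc3)c(Br)c2O[C@@H]1c1cc(OCc2ccccc2)c(OCc2ccccc2)c(OCc2ccccc2)c1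
F6 | step 12 | 8-bromo-penta-O-benzyl-epigallocatechin 3-O-(tri-O-benzylgallate)-(4β→6)-8-bromo-hexa-O-benzyl-gallocatechin | O=C(O[C@@H]1[C@@H](c2c(OCc3ccccc3)c(Br)c3c(c2OCc2ccccc2)C[C@H](OCc2ccccc2)[C@@H](c2cc(OCc4ccccc4)c(OCc4ccccc4)c(OCc4ccccc4)c2)O3)c2c(OCc3ccccc3)cc(OCc3ccccc3)c(Br)c2O[C@@H]1c1cc(OCc2ccccc2)c(OCc2ccccc2)c(OCc2ccccc2)c1)c1cc(OCc2ccccc2)c(OCc2ccccc2)c(OCc2ccccc2)c1
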